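**Plan**

- Retrosynthesis: the four phenolic O–H bonds go back to methyl ethers, and the pyranone O1–C2 bond is cut (retro-oxa-Michael). The two aryl–acyl bonds, ring A–C(=O)iPr and C4a–C4 of ring B, are then cut together to a mixed diaryl diester. The two ester C–O bonds and the two aryl–CH2 bonds lead back to one phenol and formaldehyde.
- Enabling feature: rings A and B are both methylphloroglucinol units. In each, the acyl carbon is ortho to a phenolic oxygen (a ring A OH; O1 on C8a of ring B), the para carbon carries CH3 (C6 in ring B) and the other ortho carbon carries the CH2 bridge (C8 in ring B). Both aryl–acyl bonds are therefore the same ortho-hydroxyaryl ketone bond, each with one open site.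
- Forward: C–H borylation and oxidation give 3,5-dimethoxy-4-methylphenol; formaldehyde joins two molecules; two successive esterifications give the isobutyrate/3-methylbut-2-enoate diester; one irradiation moves both acyl groups from O to C. The pyranone, the only ring formed, then closes by oxa-Michael addition, and BBr3 frees the phenols.
- Stereochemistry: none; the target has no stereocentre and no stereogenic double bond.

Key step: step 6

Remark: 3,5-dimethoxy-4-methylphenol is made from 2,6-dimethoxytoluene, because peracid oxidation of the corresponding benzaldehyde, whose ring carbon is only meta to both methoxy groups, would be expected to give mainly the benzoic acid.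

**Route**

Step 1
Reactants: 1 1,3-dimethoxy-2-methylbenzene (2,6-dimethoxytoluene)
Product: 2 2-(3,5-dimethoxy-4-methylphenyl)-4,4,5,5-tetramethyl-1,3,2-dioxaborolane
Conditions: [Ir(OMe)(cod)]2 (1.5 mol%), 4,4'-di-tert-butyl-2,2'-bipyridine (3 mol%), B2pin2 (1.0 equiv), THF, 80 °C
Reagents that add atoms: bis(pinacolato)diboron, CC1(C)OB(OC1(C)C)B1OC(C)(C)C(C)(C)O1
Why: Iridium-catalysed aromatic C–H borylation is sterically controlled, and in this 1,2,3-trisubstituted arene only the C–H para to the methyl group has no ortho substituent.

Step 2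
Reactants: 2 2-(3,5-dimethoxy-4-methylphenyl)-4,4,5,5-tetramethyl-1,3,2-dioxaborolane
Product: 3 3,5-dimethoxy-4-methylphenol
Conditions: 2KHSO5·KHSO4·K2SO4 (Oxone), acetone/H2O, 0 °C → rt; aq. NaHSO3
Reagents that add atoms: potassium peroxymonosulfate, [K+].[O-]S(=O)(=O)OO
Why: Ipso-hydroxylation of the aryl boronate (1,2-aryl shift from boron to peroxide oxygen, then hydrolysis) is the standard companion of C–H borylation for making 3,5-disubstituted phenols.

Step 3
Reactants: 3 3,5-dimethoxy-4-methylphenol (two molecules); 4 formaldehyde
Product: 5 2,2'-methylenebis(3,5-dimethoxy-4-methylphenol)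
Conditions: 37% aq. CH2O (0.25 equiv), conc. HCl (cat.), MeOH, 40 °C; excess 3 recovered
Reagents that add atoms: none
Why: Acid-catalysed phenol–formaldehyde condensation (hydroxymethylation, then Friedel–Crafts alkylation) can only occur at the two equivalent carbons ortho to OH because the para carbon carries methyl, and the excess of 3 should hold the condensation at the dimer.

Step 4
Reactants: 5 2,2'-methylenebis(3,5-dimethoxy-4-methylphenol); 6 2-methylpropanoyl chloride (isobutyryl chloride)
Product: 7 2-[(6-hydroxy-2,4-dimethoxy-3-methylphenyl)methyl]-3,5-dimethoxy-4-methylphenyl 2-methylpropanoate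
Conditions: 6 (1.0 equiv, slow addition), Et3N (1.1 equiv), CH2Cl2, −20 → 0 °C
Reagents that add atoms: none
Why: O-acylation with one equivalent of acid chloride is established for mono-esterifying hydrogen-bonded 2,2'-methylenebisphenols; the symmetric diester and unreacted 5 are separable and recyclable, and acyl transfer between the two oxygens is degenerate.

Step 5
Reactants: 7 2-[(6-hydroxy-2,4-dimethoxy-3-methylphenyl)methyl]-3,5-dimethoxy-4-methylphenyl 2-methylpropanoate; 8 3-methylbut-2-enoyl chloride (3,3-dimethylacryloyl chloride)
Product: 9 2-{[2,4-dimethoxy-3-methyl-6-(2-methylpropanoyloxy)phenyl]methyl}-3,5-dimethoxy-4-methylphenyl 3-methylbut-2-enoate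
Conditions: 8 (1.3 equiv), pyridine (3 equiv), CH2Cl2, 0 °C → rt
Reagents that add atoms: none
Why: Esterification of the remaining phenol with the acid chloride; the weak base pyridine is chosen so that γ-deprotonation to a vinylketene, which would deconjugate the ester, stays slow.

Step 6
Reactants: 9 2-{[2,4-dimethoxy-3-methyl-6-(2-methylpropanoyloxy)phenyl]methyl}-3,5-dimethoxy-4-methylphenyl 3-methylbut-2-enoate
Product: 12 1-[2-hydroxy-3-{[2-hydroxy-4,6-dimethoxy-5-methyl-3-(2-methylpropanoyl)phenyl]methyl}-4,6-dimethoxy-5-methylphenyl]-3-methylbut-2-en-1-one, via ring-A-rearranged monoester 10 (not isolated), via ring-B-rearranged monoester 11 (not isolated)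
Conditions: hν (254 nm, low-pressure Hg lamps, quartz), degassed cyclohexane (2 mM), N2, 20 °C
Reagents that add atoms: none
Why: Each excited aryl ester breaks its ArO–C(=O) bond homolytically to a solvent-caged aryloxyl/acyl radical pair, which recombines at the ortho carbon to a 6-acylcyclohexa-2,4-dienone that tautomerises to the hydrogen-bonded ortho-hydroxy ketone; the two esters react in turn through 10 and 11. The closest known reaction is the photo-Fries rearrangement of aryl alkanoates and of aryl 3-methylbut-2-enoates, the latter being an established entry to the enone precursors of 2,2-dimethylchroman-4-ones. No ring is closed and no stereocentre is formed; the step forms the ring A–C(=O)iPr bond and the C4a–C4 bond. Each acyl group must return to its own ring at one carbon: in-cage recombination outruns diffusion and decarbonylation, the para carbon carries methyl, the other ortho carbon carries the CH2 bridge, and recombination at those substituted carbons gives non-enolisable dienones that can only revert. The first-formed ortho-hydroxy ketone filters light but relaxes by excited-state proton transfer, so the second shift should be slower but the product photostable; phenols from cage escape can be re-esterified, and any 13 formed early lies on the route.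

Step 7
Reactants: 12 1-[2-hydroxy-3-{[2-hydroxy-4,6-dimethoxy-5-methyl-3-(2-methylpropanoyl)phenyl]methyl}-4,6-dimethoxy-5-methylphenyl]-3-methylbut-2-en-1-one
Product: 13 8-{[2-hydroxy-4,6-dimethoxy-5-methyl-3-(2-methylpropanoyl)phenyl]methyl}-5,7-dimethoxy-2,2,6-trimethyl-2,3-dihydro-4H-chromen-4-one
Conditions: NaOAc (2 equiv), EtOH, reflux
Reagents that add atoms: none
Why: Base-mediated intramolecular oxa-Michael addition (6-endo-trig) of an ortho-hydroxyaryl β,β-dimethyl enone is the standard closure to a 2,2-dimethylchroman-4-one, and with the C5 oxygen methylated only the C8a phenol can add.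

Step 8
Reactants: 13 8-{[2-hydroxy-4,6-dimethoxy-5-methyl-3-(2-methylpropanoyl)phenyl]methyl}-5,7-dimethoxy-2,2,6-trimethyl-2,3-dihydro-4H-chromen-4-one
Product: 14 5,7-dihydroxy-2,2,6-trimethyl-8-{[2,4,6-trihydroxy-3-methyl-5-(2-methylpropanoyl)phenyl]methyl}-2,3-dihydro-4H-chromen-4-one (CNP0186856.0)
Conditions: BBr3 (10 equiv), CH2Cl2, −78 → 0 °C; then H2O, 0 °C
Reagents that add atoms: none
Why: BBr3 cleavage of aryl methyl ethers should remove the two carbonyl-ortho ethers by chelation and the two di-ortho-substituted ethers readily, while the pyranone oxygen, a vinylogous ester oxygen, is a poor Lewis base and the low temperature spares the CH2 bridge.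

**Compound list**

1 | 1,3-dimethoxy-2-methylbenzene (2,6-dimethoxytoluene) | COc1cccc(OC)c1C | starting material
2 | 2-(3,5-dimethoxy-4-methylphenyl)-4,4,5,5-tetramethyl-1,3,2-dioxaborolane | COc1cc(B2OC(C)(C)C(C)(C)O2)cc(OC)c1C | intermediate
3 | 3,5-dimethoxy-4-methylphenol | COc1cc(O)cc(OC)c1C | intermediate
4 | formaldehyde | C=O | starting material
5 | 2,2'-methylenebis(3,5-dimethoxy-4-methylphenol) | COc1cc(O)c(Cc2c(O)cc(OC)c(C)c2OC)c(OC)c1C | intermediate
6 | 2-methylpropanoyl chloride (isobutyryl chloride) | CC(C)C(Cl)=O | starting material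
7 | 2-[(6-hydroxy-2,4-dimethoxy-3-methylphenyl)methyl]-3,5-dimethoxy-4-methylphenyl 2-methylpropanoate | COc1cc(OC(=O)C(C)C)c(Cc2c(O)cc(OC)c(C)c2OC)c(OC)c1C | intermediate
8 | 3-methylbut-2-enoyl chloride (3,3-dimethylacryloyl chloride) | CC(C)=CC(Cl)=O | starting material
9 | 2-{[2,4-dimethoxy-3-methyl-6-(2-methylpropanoyloxy)phenyl]methyl}-3,5-dimethoxy-4-methylphenyl 3-methylbut-2-enoate | COc1cc(OC(=O)C(C)C)c(Cc2c(OC(=O)C=C(C)C)cc(OC)c(C)c2OC)c(OC)c1C | intermediate
10 | 2-{[2-hydroxy-4,6-dimethoxy-5-methyl-3-(2-methylpropanoyl)phenyl]methyl}-3,5-dimethoxy-4-methylphenyl 3-methylbut-2-enoate (ring A rearranged) | COc1c(C(=O)C(C)C)c(O)c(Cc2c(OC(=O)C=C(C)C)cc(OC)c(C)c2OC)c(OC)c1C | intermediate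
11 | 2-{[2-hydroxy-4,6-dimethoxy-5-methyl-3-(3-methylbut-2-enoyl)phenyl]methyl}-3,5-dimethoxy-4-methylphenyl 2-methylpropanoate (ring B rearranged) | COc1cc(OC(=O)C(C)C)c(Cc2c(O)c(C(=O)C=C(C)C)c(OC)c(C)c2OC)c(OC)c1C | intermediate
12 | 1-[2-hydroxy-3-{[2-hydroxy-4,6-dimethoxy-5-methyl-3-(2-methylpropanoyl)phenyl]methyl}-4,6-dimethoxy-5-methylphenyl]-3-methylbut-2-en-1-one | COc1c(C(=O)C(C)C)c(O)c(Cc2c(O)c(C(=O)C=C(C)C)c(OC)c(C)c2OC)c(OC)c1C | intermediate
13 | 8-{[2-hydroxy-4,6-dimethoxy-5-methyl-3-(2-methylpropanoyl)phenyl]methyl}-5,7-dimethoxy-2,2,6-trimethyl-2,3-dihydro-4H-chromen-4-one | COc1c(C(=O)C(C)C)c(O)c(Cc2c(OC)c(C)c(OC)c3c2OC(C)(C)CC3=O)c(OC)c1C | intermediate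
14 | 5,7-dihydroxy-2,2,6-trimethyl-8-{[2,4,6-trihydroxy-3-methyl-5-(2-methylpropanoyl)phenyl]methyl}-2,3-dihydro-4H-chromen-4-one | Cc1c(O)c(Cc2c(O)c(C)c(O)c3c2OC(C)(C)CC3=O)c(O)c(C(=O)C(C)C)c1O | target

**Totals**

Total step count: 8. Longest linear sequence: 8 steps (1 → 14).

**Steps most likely to fail**

1. Step 6. After the first acyl shift the new ortho-hydroxyaryl ketone absorbs much of the 254 nm light and may quench the neighbouring ester across the CH2 bridge, so the second shift may stall; cage escape would also strip acyl groups. The fallback sets out from monoester 7 and forms the second aryl–acyl bond by electrophilic acylation instead of a second photochemical shift. Irradiating 7 alone (254 nm, cyclohexane), with one ester and no ketone present at the start, should give 1-{2-hydroxy-3-[(6-hydroxy-2,4-dimethoxy-3-methylphenyl)methyl]-4,6-dimethoxy-5-methylphenyl}-2-methylpropan-1-one F1. Warming F1 with 3-methylbut-2-enoic acid in P2O5/MeSO3H (50 °C) should acylate the only free aromatic CH (ring B, ortho to its phenol; ring A is fully substituted and deactivated) and close the pyranone through that phenol. This returns to the route at compound 13.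

2. Step 8. Cleaving the two non-chelated ethers needs prolonged exposure to BBr3 and the HBr formed from it, during which the pyranone may open and re-close on the C5 oxygen (a Wessely–Moser-type isomerisation) or the electron-rich diarylmethane bridge may be cut by acid. The fallback sets out from 13 and splits the deprotection into two mechanistically different stages. BCl3 (CH2Cl2, −78 → 0 °C) should remove only the two ethers ortho to the carbonyl groups by chelation, giving 8-{[2,4-dihydroxy-6-methoxy-5-methyl-3-(2-methylpropanoyl)phenyl]methyl}-5-hydroxy-7-methoxy-2,2,6-trimethyl-2,3-dihydro-4H-chromen-4-one F4. The two remaining hindered ethers would then be cleaved by SN2 attack of thiolate on methyl (NaSEt, DMF, 110 °C), with the substrate as a polyphenoxide and no Lewis acid present. This returns to the route at target 14.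

3. Step 3. Each ring of the dimer keeps one nucleophilic CH, so condensation may run on to trimers and higher methylene-bridged oligomers, and formaldehyde may also tie the two phenols into a cyclic acetal. The fallback sets out from phenol 3 and separates making the electrophile from the coupling. Vilsmeier–Haack formylation (POCl3, DMF, 0 °C → rt; aq. NaOAc) at the carbon ortho to OH should give 6-hydroxy-2,4-dimethoxy-3-methylbenzaldehyde F2. NaBH4 (EtOH, 0 °C) would reduce it to 2-(hydroxymethyl)-3,5-dimethoxy-4-methylphenol F3. F3 is then added slowly to an excess of 3 with TsOH (cat.) in CH2Cl2 at rt, a Friedel–Crafts benzylation through the ortho-quinone methide or benzyl cation in which the electrophile stays dilute. This returns to the route at bisphenol 5.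

**Further compounds**

F1 | step 6 | 1-{2-hydroxy-3-[(6-hydroxy-2,4-dimethoxy-3-methylphenyl)methyl]-4,6-dimethoxy-5-methylphenyl}-2-methylpropan-1-one | COc1c(C(=O)C(C)C)c(O)c(Cc2c(O)cc(OC)c(C)c2OC)c(OC)c1C
F2 | step 3 | 6-hydroxy-2,4-dimethoxy-3-methylbenzaldehyde | COc1cc(O)c(C=O)c(OC)c1C
F3 | step 3 | 2-(hydroxymethyl)-3,5-dimethoxy-4-methylphenol | COc1cc(O)c(CO)c(OC)c1C
F4 | step 8 | 8-{[2,4-dihydroxy-6-methoxy-5-methyl-3-(2-methylpropanoyl)phenyl]methyl}-5-hydroxy-7-methoxy-2,2,6-trimethyl-2,3-dihydro-4H-chromen-4-one | Cc1c(O)c(C(=O)C(C)C)c(O)c(Cc2c(OC)c(C)c(O)c3c2OC(C)(C)CC3=O)c1OC
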